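**Retrosynthetic overview**

- Feature: ring B (C1' CO2H, C2' OH, C3' H, C4' OH, C5' O-aryl, C6' pentyl) is olivetolic acid etherified at C5'. Opened at the C1'–C6' bond it is a 6-aryloxy-3,5,7-trioxododecanoic acid, which is stored as a 6-substituted 4-hydroxy-2-pyranone.
- Last disconnection (ring B, bond C1'–C6'): hydroxide opening of that pyranone and aldol aromatisation, which sets the carboxylic acid free with no ester to cleave.
- C5'–O disconnection: SN2 of the chelated 8-OH of a 6-O-PMB 6,8-dihydroxy-3-pentylisocoumarin on an α-bromo ketone flanked by the pyranone.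
- Both pentyl ketones come from hexanoyl chloride: C-acylation of lithiated 4-PMBO-6-methylpyranone, and (as the Weinreb amide) of laterally lithiated bis-MOM methyl orsellinate.
- Ring order: the isocoumarin lactone ring is closed on the bought orsellinate benzene ring (step 4); the bought pyranone ring is carried to the end and converted into ring B (step 11).

Key step: step 11

Remark: the carbon that becomes C5' is a stereocentre in 15, 16 and 17. It is carried as the racemate and becomes sp2 on aromatisation; the target is achiral.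

**Route**

Step 1
Reactants: 1 hexanoyl chloride
Product: 2 N-methoxy-N-methylhexanamide
Conditions: MeNH(OMe)·HCl, K2CO3, CH2Cl2/H2O, 0 °C → rt
Reagents that add atoms: N,O-dimethylhydroxylamine hydrochloride, Cl.CNOC
Why: Schotten–Baumann N-acylation of the amine by the acid chloride should give the Weinreb amide cleanly.

Step 2
Reactants: 3 methyl orsellinate (methyl 2,4-dihydroxy-6-methylbenzoate)
Product: 4 methyl 2,4-bis(methoxymethoxy)-6-methylbenzoate
Conditions: NaH, MOMCl, DMF, 0 °C → rt
Reagents that add atoms: chloromethyl methyl ether, COCCl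
Why: Williamson-type O-alkylation of both sodium phenoxides; full deprotonation with NaH makes the hydrogen-bonded 2-OH react as well.

Step 3
Reactants: 4 methyl 2,4-bis(methoxymethoxy)-6-methylbenzoate; 2 N-methoxy-N-methylhexanamide
Product: 6 methyl 2,4-bis(methoxymethoxy)-6-(2-oxoheptyl)benzoate, via lithiated toluate 5 (not isolated)
Conditions: LiN(iPr)2 (2 equiv), THF, −78 °C; then 2, −78 → −40 °C; aq NH4Cl
Reagents that add atoms: none
Why: Lateral (benzylic) lithiation of the ortho-toluate followed by Weinreb ketone synthesis; the chelated tetrahedral adduct stops over-addition and the doubly ortho-substituted ester resists self-condensation.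

Step 4
Reactants: 6 methyl 2,4-bis(methoxymethoxy)-6-(2-oxoheptyl)benzoate
Product: 8 6,8-dihydroxy-3-pentyl-1H-isochromen-1-one, via dihydroxy keto ester 7 (not isolated)
Conditions: HCl (3 M in MeOH), rt; evaporate; p-TsOH·H2O (cat.), toluene, reflux
Reagents that add atoms: none
Why: Acid-catalysed acetal cleavage of the MOM ethers, then acid-catalysed enol lactonisation of the 2-(2-oxoalkyl)benzoate with loss of methanol, should give the isocoumarin; distilling off methanol drives the closure.

Step 5
Reactants: 8 6,8-dihydroxy-3-pentyl-1H-isochromen-1-one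
Product: 9 8-hydroxy-6-[(4-methoxyphenyl)methoxy]-3-pentyl-1H-isochromen-1-one
Conditions: PMBCl (1.05 equiv), K2CO3, DMF, rt
Reagents that add atoms: 4-methoxybenzyl chloride, COc1ccc(CCl)cc1
Why: Site-selective Williamson etherification; the 6-OH (para to the lactone carbonyl, more acidic, not chelated) is alkylated while the 8-OH stays hydrogen-bonded to C1=O.

Step 6
Reactants: 10 4-hydroxy-6-methyl-2H-pyran-2-one (triacetic acid lactone)
Product: 11 4-[(4-methoxyphenyl)methoxy]-6-methyl-2H-pyran-2-one
Conditions: 4-methoxybenzyl alcohol, PPh3, DIAD, THF, 0 °C → rt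
Reagents that add atoms: 4-methoxybenzyl alcohol, COc1ccc(CO)cc1
Why: Mitsunobu O-alkylation of the acidic 4-hydroxypyranone should give the 4-alkoxy-2-pyranone and avoid the C3-alkylation that benzylic halides can cause.

Step 7
Reactants: 11 4-[(4-methoxyphenyl)methoxy]-6-methyl-2H-pyran-2-one; 1 hexanoyl chloride
Product: 13 4-[(4-methoxyphenyl)methoxy]-6-(2-oxoheptyl)-2H-pyran-2-one, via lithiated pyranone 12 (not isolated)
Conditions: 11 (2 equiv), LiN(iPr)2 (2 equiv), THF, −78 °C; then 1 (1 equiv), −78 °C; aq NH4Cl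
Reagents that add atoms: none
Why: Claisen-type C-acylation of the vinylogous lithium enolate formed at the 6-methyl group; the second equivalent of anion takes the more acidic proton of the product, so no free amide base meets the acid chloride and diacylation is avoided (the surplus 11 is recovered).

Step 8
Reactants: 13 4-[(4-methoxyphenyl)methoxy]-6-(2-oxoheptyl)-2H-pyran-2-one
Product: 15 6-(1-bromo-2-oxoheptyl)-4-[(4-methoxyphenyl)methoxy]-2H-pyran-2-one (racemic), via lithium enolate 14 (not isolated)
Conditions: LiN(SiMe3)2 (1.05 equiv), THF, −78 °C; cannulated into N-bromosuccinimide (1.05 equiv), THF, −78 °C; aq NH4Cl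
Reagents that add atoms: N-bromosuccinimide, O=C1CCC(=O)N1Br
Why: Electrophilic α-bromination of a preformed, regiodefined enolate; at −78 °C the enolate carbon reacts far faster than pyranone C3 or the PMB ring, and inverse addition limits dibromination.

Step 9
Reactants: 9 8-hydroxy-6-[(4-methoxyphenyl)methoxy]-3-pentyl-1H-isochromen-1-one; 15 6-(1-bromo-2-oxoheptyl)-4-[(4-methoxyphenyl)methoxy]-2H-pyran-2-one
Product: 16 4-[(4-methoxyphenyl)methoxy]-6-[1-({6-[(4-methoxyphenyl)methoxy]-1-oxo-3-pentyl-1H-isochromen-8-yl}oxy)-2-oxoheptyl]-2H-pyran-2-one (racemic)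
Conditions: K2CO3, DMF, 0 °C → rt
Reagents that add atoms: none
Why: Williamson ether synthesis by SN2 of the 8-phenoxide on a carbonyl-activated secondary bromide, as with 2-halo-1,3-dicarbonyl compounds and phenols; Dieckmann attack of the product carbanion on the isocoumarin carbonyl would give a quaternary, non-enolisable diketone and is thermodynamically uphill.

Step 10
Reactants: 16 the bis-PMB ether
Product: 17 4-hydroxy-6-{1-[(6-hydroxy-1-oxo-3-pentyl-1H-isochromen-8-yl)oxy]-2-oxoheptyl}-2H-pyran-2-one (racemic)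
Conditions: TFA (10 vol%), pentamethylbenzene, CH2Cl2, 0 °C
Reagents that add atoms: none
Why: Acidolysis of the two PMB ethers, both on acidic oxygens (a vinylogous acid and a phenol conjugated to the lactone carbonyl); pentamethylbenzene traps the benzylic cation by Friedel–Crafts alkylation, and lactones, ketone and ether are acid-stable at this temperature.

Step 11
Reactants: 17 4-hydroxy-6-{1-[(6-hydroxy-1-oxo-3-pentyl-1H-isochromen-8-yl)oxy]-2-oxoheptyl}-2H-pyran-2-one
Product: 20 4,6-dihydroxy-3-[(6-hydroxy-1-oxo-3-pentyl-1H-isochromen-8-yl)oxy]-2-pentylbenzoic acid (target), via triketo acid 18 (not isolated), via aldol adduct 19 (not isolated)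
Conditions: KOH (1 M, aq, degassed), 0 °C → rt, Ar; then HCl (2 M), 0 °C, to pH 2; TFA, CH2Cl2, rt only if the isocoumarin lactone has opened
Reagents that add atoms: potassium hydroxide, [K+].[OH-]
Why: Hydroxide adds to the pyranone C2 carbonyl and opens the lactone to the 3,5,7-triketo carboxylate 18, the known base-induced route from 4-hydroxy-6-(2-oxoalkyl)-2-pyranones to orsellinic-type acids. The enolate of the C2' ketone, whose carbon C1' also bears the carboxylate, adds to the hexanoyl carbonyl C6' in a 6-(enolendo)-exo-trig aldol that closes ring B; adduct 19 then loses water by E1cB and enolises at C2' and C4' to the aromatic ring. No stereocentre remains, since the racemic C5' centre of 17 and the centres of 19 all become sp2. The step needs the C1'→C6' aldol to win over Claisen closure onto the carboxyl carbon, over aldol of the hexanoyl α-methylene onto the C2' ketone, and over attack of the C5' carbanion on the isocoumarin C1. In water the carboxyl is an unreactive carboxylate and the lactone carbonyl is deactivated by the para 6-phenoxide; of the two carbons that can reach a six-membered ring, C1' (between ketone and carboxylate) enolises far more readily than the hexanoyl α-methylene; and the C5' closure would give a quaternary 3-coumaranone. Low temperature and cold acidification should keep the β-resorcylic acid from decarboxylating, and any isocoumarin opened to its keto acid should reclose under the brief TFA treatment.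

**Compound list**

1 | hexanoyl chloride | CCCCCC(Cl)=O | starting material
2 | N-methoxy-N-methylhexanamide | CCCCCC(=O)N(C)OC | intermediate
3 | methyl orsellinate (methyl 2,4-dihydroxy-6-methylbenzoate) | COC(=O)c1c(C)cc(O)cc1O | starting material
4 | methyl 2,4-bis(methoxymethoxy)-6-methylbenzoate | COC(=O)c1c(C)cc(OCOC)cc1OCOC | intermediate
5 | methyl 2-(lithiomethyl)-4,6-bis(methoxymethoxy)benzoate (lithiated toluate) | [Li]Cc1cc(OCOC)cc(OCOC)c1C(=O)OC | intermediate (not isolated)
6 | methyl 2,4-bis(methoxymethoxy)-6-(2-oxoheptyl)benzoate | CCCCCC(=O)Cc1cc(OCOC)cc(OCOC)c1C(=O)OC | intermediate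
7 | methyl 2,4-dihydroxy-6-(2-oxoheptyl)benzoate (dihydroxy keto ester) | CCCCCC(=O)Cc1cc(O)cc(O)c1C(=O)OC | intermediate (not isolated)
8 | 6,8-dihydroxy-3-pentyl-1H-isochromen-1-one | CCCCCc1cc2cc(O)cc(O)c2c(=O)o1 | intermediate
9 | 8-hydroxy-6-[(4-methoxyphenyl)methoxy]-3-pentyl-1H-isochromen-1-one | CCCCCc1cc2cc(OCc3ccc(OC)cc3)cc(O)c2c(=O)o1 | intermediate
10 | 4-hydroxy-6-methyl-2H-pyran-2-one (triacetic acid lactone) | Cc1cc(O)cc(=O)o1 | starting material
11 | 4-[(4-methoxyphenyl)methoxy]-6-methyl-2H-pyran-2-one | Cc1cc(OCc2ccc(OC)cc2)cc(=O)o1 | intermediate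
12 | 6-(lithiomethyl)-4-[(4-methoxyphenyl)methoxy]-2H-pyran-2-one (lithiated pyranone) | [Li]Cc1cc(OCc2ccc(OC)cc2)cc(=O)o1 | intermediate (not isolated)
13 | 4-[(4-methoxyphenyl)methoxy]-6-(2-oxoheptyl)-2H-pyran-2-one | CCCCCC(=O)Cc1cc(OCc2ccc(OC)cc2)cc(=O)o1 | intermediate
14 | lithium enolate of 13 (enolate geometry not defined) | [Li]OC(CCCCC)=Cc1cc(OCc2ccc(OC)cc2)cc(=O)o1 | intermediate (not isolated)
15 | 6-(1-bromo-2-oxoheptyl)-4-[(4-methoxyphenyl)methoxy]-2H-pyran-2-one (racemic) | CCCCCC(=O)C(Br)c1cc(OCc2ccc(OC)cc2)cc(=O)o1 | intermediate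
16 | 4-[(4-methoxyphenyl)methoxy]-6-[1-({6-[(4-methoxyphenyl)methoxy]-1-oxo-3-pentyl-1H-isochromen-8-yl}oxy)-2-oxoheptyl]-2H-pyran-2-one (racemic) | CCCCCC(=O)C(Oc1cc(OCc2ccc(OC)cc2)cc2cc(CCCCC)oc(=O)c12)c1cc(OCc2ccc(OC)cc2)cc(=O)o1 | intermediate
17 | 4-hydroxy-6-{1-[(6-hydroxy-1-oxo-3-pentyl-1H-isochromen-8-yl)oxy]-2-oxoheptyl}-2H-pyran-2-one (racemic) | CCCCCC(=O)C(Oc1cc(O)cc2cc(CCCCC)oc(=O)c12)c1cc(O)cc(=O)o1 | intermediate
18 | 6-[(6-hydroxy-1-oxo-3-pentyl-1H-isochromen-8-yl)oxy]-3,5,7-trioxododecanoic acid (racemic; formed as its potassium salts) | CCCCCC(=O)C(Oc1cc(O)cc2cc(CCCCC)oc(=O)c12)C(=O)CC(=O)CC(=O)O | intermediate (not isolated)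
19 | 2-hydroxy-3-[(6-hydroxy-1-oxo-3-pentyl-1H-isochromen-8-yl)oxy]-4,6-dioxo-2-pentylcyclohexane-1-carboxylic acid (mixture of stereoisomers) | CCCCCC1(O)C(C(=O)O)C(=O)CC(=O)C1Oc1cc(O)cc2cc(CCCCC)oc(=O)c12 | intermediate (not isolated)
20 | 4,6-dihydroxy-3-[(6-hydroxy-1-oxo-3-pentyl-1H-isochromen-8-yl)oxy]-2-pentylbenzoic acid | CCCCCc1cc2cc(O)cc(Oc3c(O)cc(O)c(C(=O)O)c3CCCCC)c2c(=O)o1 | target

**Step count and risks**

Total steps: 11. Longest linear sequence: 7 steps (steps 2, 3, 4, 5, 9, 10, 11 from methyl orsellinate; the same length from hexanoyl chloride through step 1).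

Steps most likely to fail:

1. Step 11. Hydroxide may cleave the hexanoyl group by retro-Claisen fragmentation before ring B closes, the isocoumarin lactone may open and fail to reclose cleanly, or the acid may decarboxylate on acidification. Fallback: ring B is brought in preformed and the C5'–O bond is made by Ullmann coupling, setting out from 9 and coming back at the target 20. Commercial olivetolic acid would be perbenzylated (BnBr, K2CO3, DMF) to benzyl 2,4-bis(benzyloxy)-6-pentylbenzoate F1. Iodination para to the 2-benzyloxy group (N-iodosuccinimide, cat. TFA, MeCN) should give benzyl 4,6-bis(benzyloxy)-3-iodo-2-pentylbenzoate F2. Coupling with 9 (CuI, picolinic acid, K3PO4, DMSO, 90 °C) should give benzyl 4,6-bis(benzyloxy)-3-({6-[(4-methoxyphenyl)methoxy]-1-oxo-3-pentyl-1H-isochromen-8-yl}oxy)-2-pentylbenzoate F3. Hydrogenolysis (H2, Pd/C, EtOAc) of the three benzyl groups and the PMB ether would then give 20.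

2. Step 9. The phenoxide may attack bromine instead of carbon, or simply deprotonate the acidic bromide, so that reduction and self-condensation of 15 replace the SN2 reaction. Fallback: the ether is made by carbenoid O–H insertion instead, setting out from 13 (with 9) and coming back at 16. Regitz diazo transfer to 13 (4-acetamidobenzenesulfonyl azide, DBU, MeCN, 0 °C) should give 6-(1-diazo-2-oxoheptyl)-4-[(4-methoxyphenyl)methoxy]-2H-pyran-2-one F4. Slow addition of this to 9 and Rh2(OAc)4 (cat.) in CH2Cl2 should insert the carbenoid into the 8-O–H bond and give 16.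

3. Step 8. Proton transfer between the product and unreacted enolate may lead to over-bromination, and some bromination at pyranone C3 may occur. Fallback: the leaving group is introduced through oxygen, setting out from 13 and coming back at 15. Enolate oxidation (LiN(SiMe3)2, THF, −78 °C; 3-phenyl-2-(phenylsulfonyl)oxaziridine) should give 6-(1-hydroxy-2-oxoheptyl)-4-[(4-methoxyphenyl)methoxy]-2H-pyran-2-one F5 (racemic). Appel bromination (CBr4, PPh3, CH2Cl2, 0 °C) would convert this into 15.

**Further compounds**

F1 | step 11 | benzyl 2,4-bis(benzyloxy)-6-pentylbenzoate | CCCCCc1cc(OCc2ccccc2)cc(OCc2ccccc2)c1C(=O)OCc1ccccc1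
F2 | step 11 | benzyl 4,6-bis(benzyloxy)-3-iodo-2-pentylbenzoate | CCCCCc1c(I)c(OCc2ccccc2)cc(OCc2ccccc2)c1C(=O)OCc1ccccc1
F3 | step 11 | benzyl 4,6-bis(benzyloxy)-3-({6-[(4-methoxyphenyl)methoxy]-1-oxo-3-pentyl-1H-isochromen-8-yl}oxy)-2-pentylbenzoate | CCCCCc1cc2cc(OCc3ccc(OC)cc3)cc(Oc3c(OCc4ccccc4)cc(OCc4ccccc4)c(C(=O)OCc4ccccc4)c3CCCCC)c2c(=O)o1
F4 | step 9 | 6-(1-diazo-2-oxoheptyl)-4-[(4-methoxyphenyl)methoxy]-2H-pyran-2-one | CCCCCC(=O)C(=[N+]=[N-])c1cc(OCc2ccc(OC)cc2)cc(=O)o1
F5 | step 8 | 6-(1-hydroxy-2-oxoheptyl)-4-[(4-methoxyphenyl)methoxy]-2H-pyran-2-one (racemic) | CCCCCC(=O)C(O)c1cc(OCc2ccc(OC)cc2)cc(=O)o1
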